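**Retrosynthetic overview**
- Feature used: the carbonyl carbon C4 of ring C is bonded to C4a of ring A, which lies between C5 (free hydroxyl) and C8a (bearing O1). Cutting C3–C4 and C2–H therefore leads to a salicylaldehyde whose formyl carbon is C4 and whose other ortho oxygen (O1) carries a 1-phenylvinyl group (C2, C3 and ring B).
- Ring C is the only ring formed and is closed last, by an enantioselective rhodium-catalysed intramolecular hydroacylation that also sets C2.
- The enol ether is cut at O1–C2 back to the less hindered phenol of 3-geranyl-2,6-dihydroxy-4-methoxybenzaldehyde: Mitsunobu etherification with 2-bromo-1-phenylethanol, then dehydrobromination. No protecting group is used and the aldehyde is never masked.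
- Ring A: C-geranylation of the symmetric 2,6-dihydroxy-4-methoxybenzaldehyde, which comes from 4-O-methylation of 2,4,6-trihydroxybenzaldehyde. Rings A and B are bought.

Key step: step 5

Assumption: the sense of induction of the bisphosphine in the new hydroacylation cannot be derived from precedent. The route is written for the enantiomer of DTBM-SEGPHOS that a trial run shows to deliver the 2S product.

**Route**

Step 1
Reactants: 1 2,4,6-trihydroxybenzaldehyde
Product: 2 2,6-dihydroxy-4-methoxybenzaldehyde
Conditions: Me2SO4 (1.0 equiv), K2CO3 (1.0 equiv), acetone, 0 °C to rt
Reagents that add atoms: dimethyl sulfate, COS(=O)(=O)OC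
Why: Selective phenol O-methylation (Williamson type): the 4-hydroxyl is para to the formyl group and is the only one not tied to the carbonyl by a hydrogen bond, so it is the most acidic and should react first with one equivalent of the hard electrophile, giving a symmetric product.

Step 2
Reactants: 2 2,6-dihydroxy-4-methoxybenzaldehyde; 3 geranyl bromide
Product: 4 3-[(2E)-3,7-dimethylocta-2,6-dien-1-yl]-2,6-dihydroxy-4-methoxybenzaldehyde
Conditions: KOH (10% aq), 0 °C to rt
Reagents that add atoms: none
Why: Base-mediated C-allylation of an acylphloroglucinol-type phenoxide: in water the phenoxide oxygens are shielded by solvation, so the ring carbon (ortho to one phenoxide, para to the other) attacks the allylic bromide in an SN2 reaction that keeps the E alkene, and because 2 is symmetric only one mono-C-geranyl isomer can form.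

Step 3
Reactants: 4 3-geranyl-2,6-dihydroxy-4-methoxybenzaldehyde; 5 2-bromo-1-phenylethanol (racemic)
Product: 6 6-(2-bromo-1-phenylethoxy)-3-geranyl-2-hydroxy-4-methoxybenzaldehyde (racemic)
Conditions: PPh3, DIAD, THF, 0 °C to rt
Reagents that add atoms: none
Why: Mitsunobu etherification: the hydroxyl flanked by the geranyl CH2 and the formyl group is too hindered for SN2 attack on a secondary benzylic oxyphosphonium, so the hydroxyl next to the ring C–H should react; the new benzylic stereocentre is racemic and is erased in step 4.

Step 4
Reactants: 6 6-(2-bromo-1-phenylethoxy)-3-geranyl-2-hydroxy-4-methoxybenzaldehyde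
Product: 7 3-geranyl-2-hydroxy-4-methoxy-6-[(1-phenylethenyl)oxy]benzaldehyde
Conditions: KOtBu (2.5 equiv), THF, −20 to 0 °C; pH 7 phosphate buffer work-up
Reagents that add atoms: none
Why: Base-induced dehydrobromination (E2) of a beta-bromo ether, the classical route to aryl vinyl ethers: the only hydrogen beta to bromine is the benzylic alpha-oxy hydrogen, so the 1-phenylvinyl ether is the only alkene that can form, and the non-enolisable aldehyde and the phenoxide formed by the extra base should be inert.

Step 5
Reactants: 7 3-geranyl-2-hydroxy-4-methoxy-6-[(1-phenylethenyl)oxy]benzaldehyde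
Product: 8 (2S)-6-geranylpinostrobin
Conditions: [Rh(cod)Cl]2 (2.5 mol%), DTBM-SEGPHOS (5.5 mol%, enantiomer as required for the 2S product), AgBF4 (5 mol%, AgCl filtered off), 2,6-di-tert-butyl-4-methylpyridine (10 mol%), 1,4-dioxane, 60 °C, argon
Reagents that add atoms: none
Why: Proposed new method: the cationic monovalent rhodium bisphosphine complex adds oxidatively into the formyl C–H bond to give an acyl rhodium hydride that the neighbouring 5-hydroxyl oxygen holds as a five-membered chelate (which disfavours decarbonylation), the 1,1-disubstituted enol ether alkene on the other ortho oxygen then inserts into Rh–H with hydride delivered to C2, and reductive elimination from the seven-membered acyl alkyl rhodacycle forms C3–C4. The closest known reaction types are the rhodium-catalysed enantioselective intramolecular hydroacylation of ortho-allylbenzaldehydes that carry 1,1-disubstituted alkenes and the chelation-assisted hydroacylation of alkenes by salicylaldehydes; an aryl 1-arylvinyl ether as the alkene partner has not been shown. Ring C is closed in a formal 6-endo-trig mode, since both alkene carbons (C2 and C3) become ring atoms. C2, the only new stereocentre, is fixed in the hydride transfer, where the chiral pocket of the bisphosphine selects the alkene face that turns the phenyl group away from the aryl groups on phosphorus. The step needs hydride to go to C2 and not to C3 (which would lead to a 2-methyl-2-phenylbenzofuran-3-one); this is secured by the substrate, because rhodium then sits on the unhindered primary carbon and the polarised enol ether accepts hydride at its oxygen- and phenyl-bearing carbon. The hindered pyridine keeps the medium free of acid, so the enol ether cannot condense with the aldehyde to a flavylium salt, and since no base is present the 5-hydroxyflavanone cannot racemise by opening to the chalcone.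

**Compound list**

1 | 2,4,6-trihydroxybenzaldehyde | O=Cc1c(O)cc(O)cc1O | starting material
2 | 2,6-dihydroxy-4-methoxybenzaldehyde | COc1cc(O)c(C=O)c(O)c1 | intermediate
3 | geranyl bromide, (2E)-1-bromo-3,7-dimethylocta-2,6-diene | CC(C)=CCC/C(C)=C/CBr | starting material
4 | 3-[(2E)-3,7-dimethylocta-2,6-dien-1-yl]-2,6-dihydroxy-4-methoxybenzaldehyde | COc1cc(O)c(C=O)c(O)c1C/C=C(\C)CCC=C(C)C | intermediate
5 | 2-bromo-1-phenylethanol (racemic) | OC(CBr)c1ccccc1 | starting material
6 | 6-(2-bromo-1-phenylethoxy)-3-[(2E)-3,7-dimethylocta-2,6-dien-1-yl]-2-hydroxy-4-methoxybenzaldehyde (racemic) | COc1cc(OC(CBr)c2ccccc2)c(C=O)c(O)c1C/C=C(\C)CCC=C(C)C | intermediate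
7 | 3-[(2E)-3,7-dimethylocta-2,6-dien-1-yl]-2-hydroxy-4-methoxy-6-[(1-phenylethenyl)oxy]benzaldehyde | COc1cc(OC(=C)c2ccccc2)c(C=O)c(O)c1C/C=C(\C)CCC=C(C)C | intermediate
8 | (2S)-6-geranylpinostrobin, (2S)-6-[(2E)-3,7-dimethylocta-2,6-dien-1-yl]-5-hydroxy-7-methoxy-2-phenylchroman-4-one | COc1cc2c(c(O)c1C/C=C(\C)CCC=C(C)C)C(=O)C[C@@H](c1ccccc1)O2 | target

**Step count**

Total steps: 5. Longest linear sequence: 5 steps (1 → 2 → 4 → 6 → 7 → 8).

**Steps most likely to fail**

1. Step 5 (proposed new method). The acyl rhodium hydride may decarbonylate or fail to insert the electron-rich enol ether, traces of acid may divert the substrate into flavylium formation, or the facial selectivity at C2 may be poor. The fallback uses known chemistry and takes the stereocentre from a reagent instead of a catalyst. It sets out from 4, which is etherified under the Mitsunobu conditions of step 3 with (S)-2-bromo-1-phenylethanol (O[C@H](CBr)c1ccccc1). Inversion at the benzylic carbon should give 6-[(1R)-2-bromo-1-phenylethoxy]-3-[(2E)-3,7-dimethylocta-2,6-dien-1-yl]-2-hydroxy-4-methoxybenzaldehyde F1. F1 is then treated with 3-benzyl-5-(2-hydroxyethyl)-4-methylthiazolium chloride (20 mol%) and Et3N in 1,4-dioxane at rt. The carbene converts the aldehyde into its acyl anion equivalent, which displaces the primary bromide (6-exo-tet) and forms C3–C4 without touching the stereocentre. This is the known carbene-catalysed ring closure of O-(2-haloalkyl)salicylaldehydes to chroman-4-ones. It comes back to the route at 8. The base is kept weak and the reaction time short to limit ring opening to the chalcone.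

2. Step 2. The phenoxide may be alkylated on oxygen, a second geranyl group may enter, or the allylic bromide may hydrolyse. The fallback forms the aryl–geranyl bond by cross-coupling. It sets out from 2, which is iodinated with N-iodosuccinimide (MeCN, 0 °C) at its only type of ring C–H to give 2,6-dihydroxy-3-iodo-4-methoxybenzaldehyde F2. Separately, 3 is converted with Bu3SnLi (THF, −78 °C) into tributyl[(2E)-3,7-dimethylocta-2,6-dien-1-yl]stannane F3. Stille coupling of F2 with F3 (Pd(PPh3)4, DMF, 80 °C) should join the aryl carbon to the unsubstituted allyl terminus and comes back to the route at 4.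

3. Step 3. Etherification may occur at the wrong hydroxyl or at both, or the activated bromohydrin may eliminate instead of being displaced. The fallback forms the aryl–O–vinyl bond directly by copper-mediated oxidative coupling (Chan–Lam type). It sets out from 4, which is coupled with 1-phenylvinylboronic acid (Cu(OAc)2, pyridine, 4 Å molecular sieves, air, CH2Cl2, rt). It comes back to the route at 7 and so replaces steps 3 and 4. This fallback makes no new compound (F0).

**Further compounds**

F1 | step 5 | 6-[(1R)-2-bromo-1-phenylethoxy]-3-[(2E)-3,7-dimethylocta-2,6-dien-1-yl]-2-hydroxy-4-methoxybenzaldehyde | COc1cc(O[C@@H](CBr)c2ccccc2)c(C=O)c(O)c1C/C=C(\C)CCC=C(C)C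
F2 | step 2 | 2,6-dihydroxy-3-iodo-4-methoxybenzaldehyde | COc1cc(O)c(C=O)c(O)c1I
F3 | step 2 | tributyl[(2E)-3,7-dimethylocta-2,6-dien-1-yl]stannane | CCCC[Sn](CCCC)(CCCC)C/C=C(\C)CCC=C(C)C
F0 | step 3 | none | none
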